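## Retrosynthetic overview

1. Feature: the cyclopentane ring has two neighbouring quaternary carbons, C-1 (CH3 and the 4-methylpent-3-enoyl group) and C-2 (CH3 and the CH2C(=O) chain). Their carbonyl arms sit on the same face, and the acyl carbon on C-1 is 1,5 to the ketone carbon of the C-2 chain, so one oxygen atom can join both arms in a δ-lactone ring fused cis to the carbocycle.
2. The quinone ring comes last, from its hydroquinone dimethyl ether. The C(=O)–CH2 bond next to the E-alkene comes from acylation of an arene-bearing E-allylic sulfone anion by a δ-lactone, followed by desulfonylation.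
3. That lactone (carbonyl on the C-2 arm) comes from the first template (carbonyl on C-1) by reduction to the lactol, allylation, cross-metathesis to the prenyl group and oxidative relactonisation. No protecting group is needed.
4. The first template, cis-1,6-dimethyl-3-oxabicyclo[4.3.0]nonan-2-one, is cut between C-1 and its ring CH2. This is a 5-exo-tet alkylation of the enolate of (4R)-4-(3-iodopropyl)-3,4-dimethyloxan-2-one, whose quaternary carbon stems from an enantioselective Ireland–Claisen rearrangement.
5. Order of rings: oxanone ring (step 4), cyclopentane ring (step 6), second oxanone ring (step 10, opened in step 17). The six-membered carbocycle is bought as an arene and becomes the quinone in step 20.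

Key step: step 6

Remark (assumption): the (4S,5S)-bromodiazaborolidine with Et3N in toluene/hexane is taken to give the 3R acid, by analogy with simple E-allyl propanoates. If the sense is the opposite, the (4R,5R)-reagent is used and nothing else changes.

Remark: centres that are erased later are left undefined in names and SMILES. These are C-2 of 7, C-3 of 10 and 11, and the lactol, carbinol and sulfonyl-bearing carbons.

## Route

Step 1
Reactants: 1 5-chloropent-1-yne
Product: 4 (E)-6-chloro-3-methylhex-2-en-1-ol, via alkenyldimethylalane 2 (not isolated), via lithium alkenylaluminate 3 (not isolated)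
Conditions: Me3Al, Cp2ZrCl2 (20 mol %), CH2Cl2, 0 °C → rt; volatiles removed; n-BuLi, hexane, 0 °C; (CH2O)n, THF, rt; 1 M HCl
Reagents that add atoms: trimethylaluminium, C[Al](C)C; formaldehyde (as paraformaldehyde), C=O
Why: Negishi zirconium-catalysed carboalumination adds CH3 and Al syn with Al on the terminal carbon, and hydroxymethylation of the derived aluminate keeps that geometry, so the trisubstituted alkene should form as the E isomer.

Step 2
Reactants: 4 (E)-6-chloro-3-methylhex-2-en-1-ol
Product: 5 (E)-6-chloro-3-methylhex-2-enyl propanoate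
Conditions: EtCOCl, Et3N, DMAP (cat.), CH2Cl2, 0 °C
Reagents that add atoms: propanoyl chloride, CCC(=O)Cl
Why: This is a standard O-acylation of a primary allylic alcohol with an acid chloride, which leaves the alkene and the alkyl chloride untouched.

Step 3
Reactants: 5 (E)-6-chloro-3-methylhex-2-enyl propanoate
Product: 7 (3R)-6-chloro-3-ethenyl-2,3-dimethylhexanoic acid, via boron ketene acetal 6 (not isolated)
Conditions: (4S,5S)-2-bromo-4,5-diphenyl-1,3-bis{[3,5-bis(trifluoromethyl)phenyl]sulfonyl}-1,3,2-diazaborolidine (1.2 equiv, made in the flask from the (S,S)-bis-sulfonamide and BBr3, CH2Cl2, rt, then evacuation), Et3N, toluene/hexane, −78 °C, then −20 → 4 °C; aq. work-up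
Reagents that add atoms: none
Why: In this enantioselective boron variant of the Ireland–Claisen rearrangement, soft enolisation gives chiral ketene acetal 6, which rearranges through a chair transition state where the C2-symmetric bis-sulfonamide blocks one enolate face, so the E geometry of the alkene is translated into the R quaternary carbon (the adjacent C-2 centre is planarised again in step 6).

Step 4
Reactants: 7 (3R)-6-chloro-3-ethenyl-2,3-dimethylhexanoic acid
Product: 10 (4R)-4-(3-chloropropyl)-3,4-dimethyloxan-2-one (C-3 epimers), via bis-boryl adduct 8 (not isolated), via hydroxy acid 9 (not isolated)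
Conditions: 9-BBN (2.5 equiv), THF, 0 °C → rt; NaOH, H2O2, 0 °C; 2 M HCl, rt
Reagents that add atoms: hydrogen peroxide, OO
Why: Anti-Markovnikov hydroboration–oxidation of the monosubstituted alkene (the acid is only masked as an acyloxyborane, which 9-BBN reduces very slowly) gives a δ-hydroxy acid that lactonises on acidification, helped by the quaternary carbon in the chain.

Step 5
Reactants: 10 (4R)-4-(3-chloropropyl)-3,4-dimethyloxan-2-one
Product: 11 (4R)-4-(3-iodopropyl)-3,4-dimethyloxan-2-one (C-3 epimers)
Conditions: NaI (5 equiv), acetone, reflux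
Reagents that add atoms: sodium iodide, [Na+].[I-]
Why: The Finkelstein halide exchange (SN2 at the primary carbon) is driven by precipitation of NaCl, and the lactone and the quaternary centre are inert to it.

Step 6
Reactants: 11 (4R)-4-(3-iodopropyl)-3,4-dimethyloxan-2-one
Product: 13 (1R,6R)-1,6-dimethyl-3-oxabicyclo[4.3.0]nonan-2-one, via lithium enolate 12 (not isolated)
Conditions: LiN(i-Pr)2 (1.2 equiv), THF, −78 °C, 1 h; DMPU, −78 °C → rt, 0.02 M
Reagents that add atoms: none
Why: LiN(i-Pr)2 removes the only α-hydrogen (on C-3) to give the tetrasubstituted, ring-locked enolate 12, whose C-3 carbon displaces iodide at the end of the propyl chain on C-4 in an SN2 reaction; the closest known reaction type is the intramolecular alkylation of ester and lactone enolates used to build cyclopentanes with vicinal quaternary carbons. The carbocycle closes in the 5-exo-tet mode (ring atoms C-3, C-4 and the three chain CH2 groups, with the leaving group outside the ring). The new quaternary centre (C-1 of 13, the later acyl-bearing carbon) is controlled by the existing R centre at C-4: the three-carbon tether reaches the enolate π-face only when it stands pseudo-axial, and attack perpendicular to the enolate plane places the new C–C bond on the same face as the C-4–CH2 bond, so only the cis-fused 6/5 bicycle can form and both C-3 epimers of 11 converge on it. The step needs C- over O-alkylation and cyclisation over elimination or intermolecular acylation. O-attack would require a strained seven-membered bridged ketene acetal, the primary iodide is a soft and unhindered electrophile, and high dilution with cold enolisation holds back the bimolecular paths.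

Step 7
Reactants: 13 (1R,6R)-1,6-dimethyl-3-oxabicyclo[4.3.0]nonan-2-one
Product: 14 (1R,6R)-1,6-dimethyl-3-oxabicyclo[4.3.0]nonan-2-ol (anomers)
Conditions: i-Bu2AlH (1.2 equiv), CH2Cl2, −78 °C; aq. work-up
Reagents that add atoms: none
Why: Partial reduction of a lactone with i-Bu2AlH stops at the lactol because the hindered tetrahedral aluminium alkoxide does not collapse at low temperature, and both quaternary centres are untouched.

Step 8
Reactants: 14 (1R,6R)-1,6-dimethyl-3-oxabicyclo[4.3.0]nonan-2-ol
Product: 15 1-[(1R,2R)-2-(2-hydroxyethyl)-1,2-dimethylcyclopentyl]but-3-en-1-ol (carbinol epimers)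
Conditions: allylmagnesium bromide (3 equiv), THF, 0 °C → rt; aq. NH4Cl
Reagents that add atoms: allylmagnesium bromide, C=CC[Mg]Br
Why: The small and very reactive allyl Grignard reagent adds to the open hydroxy-aldehyde tautomer of the lactol even at a neopentyl carbonyl, and the new carbinol centre forms as a mixture that is erased in step 19.

Step 9
Reactants: 15 1-[(1R,2R)-2-(2-hydroxyethyl)-1,2-dimethylcyclopentyl]but-3-en-1-ol
Product: 16 1-[(1R,2R)-2-(2-hydroxyethyl)-1,2-dimethylcyclopentyl]-4-methylpent-3-en-1-ol
Conditions: 2-methylbut-2-ene (excess), second-generation Grubbs catalyst (3 mol %), CH2Cl2, 40 °C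
Reagents that add atoms: 2-methylbut-2-ene, CC=C(C)C
Why: Olefin cross-metathesis of a terminal alkene with 2-methylbut-2-ene is the established way to turn an allyl into a prenyl group, and it avoids the γ-attack that a prenyl-metal reagent would give at the aldehyde.

Step 10
Reactants: 16 1-[(1R,2R)-2-(2-hydroxyethyl)-1,2-dimethylcyclopentyl]-4-methylpent-3-en-1-ol
Product: 18 (1R,6R)-1,6-dimethyl-2-(3-methylbut-2-enyl)-3-oxabicyclo[4.3.0]nonan-4-one, via lactol 17 (not isolated)
Conditions: TEMPO (0.2 equiv), PhI(OAc)2 (2.5 equiv), CH2Cl2, rt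
Reagents that add atoms: none
Why: In this oxidative lactonisation of a 1,5-diol, the oxoammonium species picks the unhindered primary alcohol, the aldehyde is trapped by the neighbouring secondary hydroxyl as six-membered lactol 17, and that is oxidised on to the δ-lactone, which moves the template carbonyl to the unhindered arm.

Step 11
Reactants: 19 4-methoxy-2-methylphenol
Product: 20 2-bromo-4-methoxy-6-methylphenol
Conditions: NBS (1.0 equiv), CH2Cl2, 0 °C
Reagents that add atoms: N-bromosuccinimide, O=C1CCC(=O)N1Br
Why: Electrophilic aromatic bromination is directed by the free hydroxyl to its only open ortho position, since the para position is blocked by OCH3.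

Step 12
Reactants: 20 2-bromo-4-methoxy-6-methylphenol
Product: 21 1-bromo-2,5-dimethoxy-3-methylbenzene
Conditions: MeI, K2CO3, acetone, reflux
Reagents that add atoms: iodomethane, CI
Why: Williamson ether synthesis on the phenoxide masks the future quinone as a hydroquinone dimethyl ether that tolerates organometallic reagents.

Step 13
Reactants: 21 1-bromo-2,5-dimethoxy-3-methylbenzene; 22 1-bromo-3-methylbut-2-ene (prenyl bromide)
Product: 24 2,5-dimethoxy-1-methyl-3-(3-methylbut-2-enyl)benzene, via arylmagnesium bromide 23 (not isolated)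
Conditions: Mg, THF, reflux; CuI (10 mol %), 22, 0 °C
Reagents that add atoms: none
Why: Copper-catalysed coupling of an aryl Grignard reagent with a primary allylic bromide takes place at the unhindered CH2 terminus of prenyl bromide (SN2 rather than SN2').

Step 14
Reactants: 24 2,5-dimethoxy-1-methyl-3-(3-methylbut-2-enyl)benzene
Product: 25 (E)-4-(2,5-dimethoxy-3-methylphenyl)-2-methylbut-2-en-1-ol
Conditions: SeO2 (0.3 equiv), t-BuOOH (2 equiv), salicylic acid (0.1 equiv), CH2Cl2, 0 °C → rt
Reagents that add atoms: tert-butyl hydroperoxide, CC(C)(C)OO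
Why: In this catalytic Riley-type allylic oxidation, the ene reaction with SeO2 and the following [2,3]-sigmatropic shift deliver oxygen to the methyl group trans to the chain, which sets the E-trisubstituted alkene of the target.

Step 15
Reactants: 25 (E)-4-(2,5-dimethoxy-3-methylphenyl)-2-methylbut-2-en-1-ol
Product: 26 1-[(E)-4-bromo-3-methylbut-2-enyl]-2,5-dimethoxy-3-methylbenzene
Conditions: CBr4, PPh3, CH2Cl2, 0 °C
Reagents that add atoms: tetrabromomethane, BrC(Br)(Br)Br
Why: The Appel reaction converts the primary allylic alcohol into the bromide under neutral conditions, without allylic transposition or loss of alkene geometry.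

Step 16
Reactants: 26 1-[(E)-4-bromo-3-methylbut-2-enyl]-2,5-dimethoxy-3-methylbenzene
Product: 27 {[(E)-4-(2,5-dimethoxy-3-methylphenyl)-2-methylbut-2-enyl]sulfonyl}benzene
Conditions: PhSO2Na, DMF, rt
Reagents that add atoms: sodium benzenesulfinate, [Na+].[O-]S(=O)c1ccccc1
Why: S-alkylation of the ambident sulfinate by SN2 displacement at the primary allylic carbon gives the sulfone with the E-alkene retained.

Step 17
Reactants: 18 (1R,6R)-1,6-dimethyl-2-(3-methylbut-2-enyl)-3-oxabicyclo[4.3.0]nonan-4-one; 27 {[(E)-4-(2,5-dimethoxy-3-methylphenyl)-2-methylbut-2-enyl]sulfonyl}benzene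
Product: 29 (E)-3-(benzenesulfonyl)-6-(2,5-dimethoxy-3-methylphenyl)-1-[(1R,2R)-2-(1-hydroxy-4-methylpent-3-enyl)-1,2-dimethylcyclopentyl]-4-methylhex-4-en-2-one, via lithiated sulfone 28 (not isolated)
Conditions: 27 (2.2 equiv), n-BuLi (2.1 equiv), THF, −78 °C; 18, −78 → −30 °C; AcOH quench at −78 °C (excess 27 recovered)
Reagents that add atoms: none
Why: In this Claisen-type acylation of an α-lithiated allylic sulfone by a lactone, the anion reacts at the carbon next to sulfur with the E-alkene retained, and the second equivalent of anion deprotonates the β-keto sulfone as it forms, which prevents a second addition.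

Step 18
Reactants: 29 the hydroxy β-keto sulfone
Product: 30 (E)-6-(2,5-dimethoxy-3-methylphenyl)-1-[(1R,2R)-2-(1-hydroxy-4-methylpent-3-enyl)-1,2-dimethylcyclopentyl]-4-methylhex-4-en-2-one
Conditions: SmI2 (3 equiv), THF/MeOH, −78 → −40 °C
Reagents that add atoms: none
Why: Reductive desulfonylation of an α-sulfonyl ketone by single-electron transfer expels benzenesulfinate and leaves a samarium dienolate that is protonated kinetically at the α-carbon, so the double bond should stay β,γ and E; running this before step 19 keeps a second ketone away from the enolate.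

Step 19
Reactants: 30 the hydroxy ketone
Product: 31 (E)-6-(2,5-dimethoxy-3-methylphenyl)-1-[(1R,2R)-1,2-dimethyl-2-(4-methylpent-3-enoyl)cyclopentyl]-4-methylhex-4-en-2-one
Conditions: Dess–Martin periodinane, NaHCO3, CH2Cl2, 0 °C → rt
Reagents that add atoms: none
Why: Buffered Dess–Martin oxidation converts hindered homoallylic alcohols into β,γ-unsaturated ketones without moving the double bond into conjugation, and it drains the hemiketal tautomer through its open form.

Step 20
Reactants: 31 the diketone dimethyl ether
Product: 32 2-{(E)-6-[(1R,2R)-1,2-dimethyl-2-(4-methylpent-3-enoyl)cyclopentyl]-3-methyl-5-oxohex-2-enyl}-6-methylcyclohexa-2,5-diene-1,4-dione (target)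
Conditions: (NH4)2Ce(NO3)6 (2.5 equiv), MeCN/H2O, 0 °C, 20 min
Reagents that add atoms: water, O
Why: Oxidative demethylation of a hydroquinone dimethyl ether by tetravalent cerium is fast enough at 0 °C to leave the trisubstituted alkenes and the β,γ-unsaturated ketones in place, and no stereocentre is touched.

## Compound list

1 | 5-chloropent-1-yne | C#CCCCCl | starting material
2 | [(E)-5-chloro-2-methylpent-1-enyl]dimethylalane (not isolated) | C[Al](C)/C=C(C)/CCCCl | intermediate
3 | lithium butyl[(E)-5-chloro-2-methylpent-1-enyl]dimethylaluminate (not isolated) | [Li+].CCCC[Al-](C)(C)/C=C(C)/CCCCl | intermediate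
4 | (E)-6-chloro-3-methylhex-2-en-1-ol | OC/C=C(C)/CCCCl | intermediate
5 | (E)-6-chloro-3-methylhex-2-enyl propanoate | CCC(=O)OC/C=C(C)/CCCCl | intermediate
6 | boron ketene acetal of 5 bearing the (4S,5S)-diazaborolidine (not isolated) | CC=C(OC/C=C(C)/CCCCl)OB1N(S(=O)(=O)c2cc(C(F)(F)F)cc(C(F)(F)F)c2)[C@@H](c2ccccc2)[C@@H](N1S(=O)(=O)c1cc(C(F)(F)F)cc(C(F)(F)F)c1)c1ccccc1 | intermediate
7 | (3R)-6-chloro-3-ethenyl-2,3-dimethylhexanoic acid | C=C[C@@](C)(CCCCl)C(C)C(O)=O | intermediate
8 | bis(9-borabicyclo[3.3.1]nonan-9-yl) adduct of 7, B-alkyl and acyloxy (not isolated) | B1(C2CCCC1CCC2)CC[C@@](C)(CCCCl)C(C)C(=O)OB1C2CCCC1CCC2 | intermediate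
9 | (3R)-6-chloro-3-(2-hydroxyethyl)-2,3-dimethylhexanoic acid (not isolated) | OCC[C@@](C)(CCCCl)C(C)C(O)=O | intermediate
10 | (4R)-4-(3-chloropropyl)-3,4-dimethyloxan-2-one (C-3 epimers) | O=C1OCC[C@@](C)(CCCCl)C1C | intermediate
11 | (4R)-4-(3-iodopropyl)-3,4-dimethyloxan-2-one (C-3 epimers) | O=C1OCC[C@@](C)(CCCI)C1C | intermediate
12 | lithium enolate of 11 (not isolated) | [Li+].[O-]C1=C(C)[C@](C)(CCCI)CCO1 | intermediate
13 | (1R,6R)-1,6-dimethyl-3-oxabicyclo[4.3.0]nonan-2-one (cis-fused) | O=C2[C@]1(C)CCC[C@]1(C)CCO2 | intermediate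
14 | (1R,6R)-1,6-dimethyl-3-oxabicyclo[4.3.0]nonan-2-ol (anomers) | OC2[C@]1(C)CCC[C@]1(C)CCO2 | intermediate
15 | 1-[(1R,2R)-2-(2-hydroxyethyl)-1,2-dimethylcyclopentyl]but-3-en-1-ol (carbinol epimers) | C=CCC(O)[C@]1(C)CCC[C@]1(C)CCO | intermediate
16 | 1-[(1R,2R)-2-(2-hydroxyethyl)-1,2-dimethylcyclopentyl]-4-methylpent-3-en-1-ol (carbinol epimers) | CC(C)=CCC(O)[C@]1(C)CCC[C@]1(C)CCO | intermediate
17 | (1R,6R)-1,6-dimethyl-2-(3-methylbut-2-enyl)-3-oxabicyclo[4.3.0]nonan-4-ol (not isolated) | CC(C)=CCC2[C@]1(C)CCC[C@]1(C)CC(O)O2 | intermediate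
18 | (1R,6R)-1,6-dimethyl-2-(3-methylbut-2-enyl)-3-oxabicyclo[4.3.0]nonan-4-one (C-2 epimers) | CC(C)=CCC2[C@]1(C)CCC[C@]1(C)CC(=O)O2 | intermediate
19 | 4-methoxy-2-methylphenol | COc1ccc(O)c(C)c1 | starting material
20 | 2-bromo-4-methoxy-6-methylphenol | COc1cc(C)c(O)c(Br)c1 | intermediate
21 | 1-bromo-2,5-dimethoxy-3-methylbenzene | COc1cc(C)c(OC)c(Br)c1 | intermediate
22 | 1-bromo-3-methylbut-2-ene (prenyl bromide) | CC(C)=CCBr | starting material
23 | (2,5-dimethoxy-3-methylphenyl)magnesium bromide (not isolated) | COc1cc(C)c(OC)c([Mg]Br)c1 | intermediate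
24 | 2,5-dimethoxy-1-methyl-3-(3-methylbut-2-enyl)benzene | COc1cc(C)c(OC)c(CC=C(C)C)c1 | intermediate
25 | (E)-4-(2,5-dimethoxy-3-methylphenyl)-2-methylbut-2-en-1-ol | COc1cc(C)c(OC)c(C/C=C(C)/CO)c1 | intermediate
26 | 1-[(E)-4-bromo-3-methylbut-2-enyl]-2,5-dimethoxy-3-methylbenzene | COc1cc(C)c(OC)c(C/C=C(C)/CBr)c1 | intermediate
27 | {[(E)-4-(2,5-dimethoxy-3-methylphenyl)-2-methylbut-2-enyl]sulfonyl}benzene | COc1cc(C)c(OC)c(C/C=C(C)/CS(=O)(=O)c2ccccc2)c1 | intermediate
28 | α-lithio derivative of 27 (not isolated) | COc1cc(C)c(OC)c(C/C=C(C)/C([Li])S(=O)(=O)c2ccccc2)c1 | intermediate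
29 | (E)-3-(benzenesulfonyl)-6-(2,5-dimethoxy-3-methylphenyl)-1-[(1R,2R)-2-(1-hydroxy-4-methylpent-3-enyl)-1,2-dimethylcyclopentyl]-4-methylhex-4-en-2-one | CC(C)=CCC(O)[C@]1(C)CCC[C@]1(C)CC(=O)C(/C(C)=C/Cc1cc(OC)cc(C)c1OC)S(=O)(=O)c1ccccc1 | intermediate
30 | (E)-6-(2,5-dimethoxy-3-methylphenyl)-1-[(1R,2R)-2-(1-hydroxy-4-methylpent-3-enyl)-1,2-dimethylcyclopentyl]-4-methylhex-4-en-2-one | CC(C)=CCC(O)[C@]1(C)CCC[C@]1(C)CC(=O)C/C(C)=C/Cc1cc(OC)cc(C)c1OC | intermediate
31 | (E)-6-(2,5-dimethoxy-3-methylphenyl)-1-[(1R,2R)-1,2-dimethyl-2-(4-methylpent-3-enoyl)cyclopentyl]-4-methylhex-4-en-2-one | CC(C)=CCC(=O)[C@]1(C)CCC[C@]1(C)CC(=O)C/C(C)=C/Cc1cc(OC)cc(C)c1OC | intermediate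
32 | 2-{(E)-6-[(1R,2R)-1,2-dimethyl-2-(4-methylpent-3-enoyl)cyclopentyl]-3-methyl-5-oxohex-2-enyl}-6-methylcyclohexa-2,5-diene-1,4-dione | CC(C)=CCC(=O)[C@]1(C)CCC[C@]1(C)CC(=O)C/C(C)=C/CC1=CC(=O)C=C(C)C1=O | target

## Step count and risks

Total step count: 20. Longest linear sequence: 14 steps (steps 1–10, then 17–20). The arene fragment takes 6 steps (11–16) and joins in step 17.

**Step 6 (key step).**
- What may go wrong: removal of the hindered C-3 hydrogen and bond formation between two fully substituted carbons may both be slow. Loss of HI from the side chain or intermolecular acylation of the enolate could then take over.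
- Fallback: it sets out from acid 7 and returns at 13. It closes the carbocycle on the freely rotating open-chain ester before the oxygen bridge exists, and uses lactonisation afterwards as the stereochemical filter.
- Acid 7 is esterified (MeI, K2CO3, DMF) to methyl (3R)-6-chloro-3-ethenyl-2,3-dimethylhexanoate F1. This is exchanged with NaI in acetone to methyl (3R)-3-ethenyl-6-iodo-2,3-dimethylhexanoate F2.
- F2 is cyclised with KN(SiMe3)2 in THF to methyl (2R)-2-ethenyl-1,2-dimethylcyclopentane-1-carboxylate (C-1 epimers) F3.
- Hydroboration–oxidation (9-BBN, then NaOH/H2O2) gives methyl (2R)-2-(2-hydroxyethyl)-1,2-dimethylcyclopentane-1-carboxylate (C-1 epimers) F4.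
- Only the component with ester and hydroxyethyl groups cis can close the six-membered ring (TsOH cat., toluene, reflux). That gives 13, and the unreacted component is removed by chromatography.

**Step 3.**
- What may go wrong: the rearrangement of a γ,γ-disubstituted allyl ester may be slow at the low temperature that the controller needs. Facial discrimination may be incomplete, which would erode the enantiomeric purity of every later compound.
- Fallback: it sets out from ester 5 and returns at 7. It replaces reagent control by an achiral rearrangement followed by classical resolution.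
- LiN(i-Pr)2 and Me3SiCl in THF at −78 °C give the trimethylsilyl ketene acetal of 5 F5. This rearranges on warming (ordinary Ireland–Claisen rearrangement) and after hydrolysis gives racemic 6-chloro-3-ethenyl-2,3-dimethylhexanoic acid F6.
- Fractional crystallisation with 1-phenylethylamine (the enantiomer that delivers the required C-3 configuration) gives the 1-phenylethylammonium salt of the 3R acid F7. Dilute acid then liberates 7.

**Step 17.**
- What may go wrong: the sulfonyl carbanion may enolise the lactone, or the liberated alkoxide may re-close onto the new ketone and reverse the addition. Either way both partners would be returned unchanged.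
- Fallback: it sets out from lactone 18 and returns at 31. It replaces acylation by addition to an aldehyde.
- i-Bu2AlH at −78 °C takes 18 back to lactol 17, whose open aldehyde tautomer is attacked by excess lithiated sulfone 28. This gives (E)-3-(benzenesulfonyl)-6-(2,5-dimethoxy-3-methylphenyl)-1-[(1R,2R)-2-(1-hydroxy-4-methylpent-3-enyl)-1,2-dimethylcyclopentyl]-4-methylhex-4-en-2-ol F8.
- Dess–Martin periodinane oxidises both carbinols to (E)-3-(benzenesulfonyl)-6-(2,5-dimethoxy-3-methylphenyl)-1-[(1R,2R)-1,2-dimethyl-2-(4-methylpent-3-enoyl)cyclopentyl]-4-methylhex-4-en-2-one F9.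
- Aluminium amalgam in aqueous THF removes the sulfonyl group from F9 to give 31.

## Further compounds

F1 | step 6 | methyl (3R)-6-chloro-3-ethenyl-2,3-dimethylhexanoate | C=C[C@@](C)(CCCCl)C(C)C(=O)OC
F2 | step 6 | methyl (3R)-3-ethenyl-6-iodo-2,3-dimethylhexanoate | C=C[C@@](C)(CCCI)C(C)C(=O)OC
F3 | step 6 | methyl (2R)-2-ethenyl-1,2-dimethylcyclopentane-1-carboxylate (C-1 epimers) | COC(=O)C1(C)CCC[C@]1(C)C=C
F4 | step 6 | methyl (2R)-2-(2-hydroxyethyl)-1,2-dimethylcyclopentane-1-carboxylate (C-1 epimers) | COC(=O)C1(C)CCC[C@]1(C)CCO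
F5 | step 3 | trimethylsilyl ketene acetal of 5 | CC=C(OC/C=C(C)/CCCCl)O[Si](C)(C)C
F6 | step 3 | racemic 6-chloro-3-ethenyl-2,3-dimethylhexanoic acid | C=CC(C)(CCCCl)C(C)C(O)=O
F7 | step 3 | 1-phenylethylammonium (3R)-6-chloro-3-ethenyl-2,3-dimethylhexanoate (amine drawn without its configuration) | C=C[C@@](C)(CCCCl)C(C)C([O-])=O.CC([NH3+])c1ccccc1
F8 | step 17 | (E)-3-(benzenesulfonyl)-6-(2,5-dimethoxy-3-methylphenyl)-1-[(1R,2R)-2-(1-hydroxy-4-methylpent-3-enyl)-1,2-dimethylcyclopentyl]-4-methylhex-4-en-2-ol | CC(C)=CCC(O)[C@]1(C)CCC[C@]1(C)CC(O)C(/C(C)=C/Cc1cc(OC)cc(C)c1OC)S(=O)(=O)c1ccccc1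
F9 | step 17 | (E)-3-(benzenesulfonyl)-6-(2,5-dimethoxy-3-methylphenyl)-1-[(1R,2R)-1,2-dimethyl-2-(4-methylpent-3-enoyl)cyclopentyl]-4-methylhex-4-en-2-one | CC(C)=CCC(=O)[C@]1(C)CCC[C@]1(C)CC(=O)C(/C(C)=C/Cc1cc(OC)cc(C)c1OC)S(=O)(=O)c1ccccc1
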